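**Plan**

- Retrosynthesis: both a3–a4 bonds are cut together (a3 = the S methine β to each ester carbonyl, a4 = the ethylidene carbon that carries CHO). Then the two ester C–O bonds are cut, then in the core C1′–CH2O, C2–CH3, C3–CH2O and C4–C1′ (core labels: cyclopentane C1 O-acyl, C2 methyl, C3 CH2OH, C4 bearing the exocyclic methine C1′, C5 CH2).
- Enabling feature: both acyl groups are the same (E)-4-formyl-3-(2-oxoethyl)hex-4-enoyl unit. Each a3 lies β to an ester carbonyl and far from the only ring (the cyclopentane), so one chiral catalyst can add one alkenyl reagent to both enoates of a core bis-enoate.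
- Forward: the cyclopentane is bought as monoacetate 1. The C4 arm, then C3/C2, then the C1 oxygen are set around it. A temporary bridged δ-lactone (closed in step 7, opened in step 10) fixes C1′. Acid 20 is attached twice, boronic acid 28 is added twice, and deprotection/oxidation finish.
- Stereochemistry: C4 from 1 (net retention in the palladium alkylation); C3 and C2 by anti addition/alkylation on the enone; C1 by hydride anti to methyl, then Mitsunobu inversion; C1′ by exo-face aldol of the bicyclic lactone enolate; both a3 by (R)-BINAP–rhodium; ethylidene geometry from (Z)-2-iodobut-2-enal with retention.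

Key step: step 17

Remark: the saturated aldehydes are carried as diethyl acetals, chosen because 4,4-diethoxybut-1-ene is commercial; 1 is taken as the commercial (1S,4R) enantiomer.

**Route**

Step 1
Reactants: 1 (1S,4R)-cis-4-acetoxycyclopent-2-en-1-ol; 2 dimethyl malonate
Product: 3 dimethyl 2-[(1R,4S)-4-hydroxycyclopent-2-en-1-yl]propanedioate (malonate cis to OH)
Conditions: NaH, THF, 0 °C; Pd(PPh3)4 (3 mol %), rt
Reagents that add atoms: none
Why: Tsuji–Trost allylic alkylation: zerovalent palladium ionises the acetate with inversion and the malonate anion attacks the allyl terminus remote from the hydroxyl anti to palladium, so net retention places the chain cis to OH and fixes core C4.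

Step 2
Reactants: 3 dimethyl 2-[(1R,4S)-4-hydroxycyclopent-2-en-1-yl]propanedioate
Product: 4 methyl 2-[(1S,4S)-4-hydroxycyclopent-2-en-1-yl]acetate
Conditions: NaCl, H2O (2 equiv), DMSO, 150 °C
Reagents that add atoms: none
Why: Krapcho dealkoxycarbonylation: chloride demethylates one ester and the carboxylate loses CO2 under neutral conditions that leave the stereocentres and the allylic alcohol alone.

Step 3
Reactants: 4 methyl 2-[(1S,4S)-4-hydroxycyclopent-2-en-1-yl]acetate
Product: 5 methyl 2-[(1S)-4-oxocyclopent-2-en-1-yl]acetate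
Conditions: MnO2 (activated, excess), CH2Cl2, rt
Reagents that add atoms: none
Why: Allylic alcohol oxidation with MnO2 is neutral, so the γ-stereocentre (core C4) is not enolised and the double bond should not move.

Step 4
Reactants: 5 methyl 2-[(1S)-4-oxocyclopent-2-en-1-yl]acetate; 6 (chloromethyl)dimethyl(propan-2-yloxy)silane
Product: 9 methyl 2-[(1S,2S,3R)-2-{[dimethyl(propan-2-yloxy)silyl]methyl}-3-methyl-4-oxocyclopentyl]acetate, via Grignard reagent 7 (not isolated), via magnesium enolate 8 (not isolated)
Conditions: 6, Mg, THF, rt; CuI (10 mol %), 5, THF, −78 → −40 °C; MeI, HMPA, −40 → 0 °C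
Reagents that add atoms: iodomethane, CI
Why: Copper-catalysed 1,4-addition of the hydroxymethyl-anion equivalent 7 anti to the C4 arm, then C-methylation of enolate 8 anti to the new C3 substituent (conjugate addition–enolate alkylation), should leave all three ring substituents mutually trans, which is also the thermodynamic arrangement at the epimerisable C2.

Step 5
Reactants: 9 methyl 2-[(1S,2S,3R)-2-{[dimethyl(propan-2-yloxy)silyl]methyl}-3-methyl-4-oxocyclopentyl]acetate
Product: 10 methyl 2-[(1S,2S,3R)-2-(hydroxymethyl)-3-methyl-4-oxocyclopentyl]acetate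
Conditions: 30 % aq H2O2, KF, KHCO3, THF/MeOH (1:1), rt
Reagents that add atoms: hydrogen peroxide, OO
Why: Tamao–Fleming oxidation: fluoride-assisted attack of peroxide on the alkoxysilane and 1,2-shift of carbon from silicon to oxygen give the primary alcohol, with ketone and ester tolerated under bicarbonate buffering.

Step 6
Reactants: 10 methyl 2-[(1S,2S,3R)-2-(hydroxymethyl)-3-methyl-4-oxocyclopentyl]acetate
Product: 11 methyl 2-[(1S,2S,3R)-2-({[tert-butyl(dimethyl)silyl]oxy}methyl)-3-methyl-4-oxocyclopentyl]acetate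
Conditions: TBSCl, imidazole, DMF, rt
Reagents that add atoms: tert-butyldimethylsilyl chloride, CC(C)(C)[Si](C)(C)Cl
Why: Standard silylation of the primary alcohol, which keeps this hydroxyl from lactonising with the C4 arm and stays to the end.

Step 7
Reactants: 11 methyl 2-[(1S,2S,3R)-2-({[tert-butyl(dimethyl)silyl]oxy}methyl)-3-methyl-4-oxocyclopentyl]acetate
Product: 13 (1S,5S,6S,7R)-6-({[tert-butyl(dimethyl)silyl]oxy}methyl)-7-methyl-2-oxabicyclo[3.2.1]octan-3-one, via hydroxy ester 12 (not isolated)
Conditions: LiBH(s-Bu)3, THF, −78 °C → rt; then PPTS (10 mol %), PhMe, 80 °C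
Reagents that add atoms: none
Why: Diastereoselective ketone reduction by a bulky trialkylborohydride from the face opposite the α-methyl group (and opposite the C4 arm) should give the C1 alcohol cis to both, and only this epimer can close onto the acetate arm by transesterification to the bridged δ-lactone.

Step 8
Reactants: 13 (1S,5S,6S,7R)-6-({[tert-butyl(dimethyl)silyl]oxy}methyl)-7-methyl-2-oxabicyclo[3.2.1]octan-3-one
Product: 15 (1S,4S,5R,6S,7R)-6-({[tert-butyl(dimethyl)silyl]oxy}methyl)-4-(hydroxymethyl)-7-methyl-2-oxabicyclo[3.2.1]octan-3-one (4-exo), via lithium enolate 14 (not isolated)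
Conditions: LiN(i-Pr)2, THF, −78 °C; CH2O (dry THF solution), −78 → −40 °C; AcOH
Reagents that add atoms: formaldehyde, C=O
Why: Aldol addition of the lactone enolate to monomeric formaldehyde; as with other bicyclo[3.2.1]octan-3-one-type enolates the electrophile should enter axially on the exo face (side of the one-carbon bridge, core C5), away from the substituted two-carbon bridge, which sets C1′ and makes its two arms chemically different.

Step 9
Reactants: 15 (1S,4S,5R,6S,7R)-6-({[tert-butyl(dimethyl)silyl]oxy}methyl)-4-(hydroxymethyl)-7-methyl-2-oxabicyclo[3.2.1]octan-3-one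
Product: 16 (1S,4S,5R,6S,7R)-4,6-bis({[tert-butyl(dimethyl)silyl]oxy}methyl)-7-methyl-2-oxabicyclo[3.2.1]octan-3-one
Conditions: TBSCl, imidazole, DMF, rt
Reagents that add atoms: tert-butyldimethylsilyl chloride, CC(C)(C)[Si](C)(C)Cl
Why: Standard silylation; this arm becomes the free CH2OH on C1′ of the target.

Step 10
Reactants: 16 (1S,4S,5R,6S,7R)-4,6-bis({[tert-butyl(dimethyl)silyl]oxy}methyl)-7-methyl-2-oxabicyclo[3.2.1]octan-3-one
Product: 17 (1S,2R,3S,4R)-4-[(2R)-1-{[tert-butyl(dimethyl)silyl]oxy}-3-hydroxypropan-2-yl]-3-({[tert-butyl(dimethyl)silyl]oxy}methyl)-2-methylcyclopentan-1-ol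
Conditions: LiAlH4, THF, −20 → 0 °C; aq. potassium sodium tartrate
Reagents that add atoms: none
Why: Hydride reduction of the lactone releases the arm to be acylated and the C1 hydroxyl in one operation; β-silyloxy esters are reduced cold without silyl migration, so C1′ should not scramble.

Step 11
Reactants: 18 4,4-diethoxybut-1-ene; 19 acrylic acid
Product: 20 (2E)-5,5-diethoxypent-2-enoic acid
Conditions: second-generation Grubbs catalyst RuCl2(H2IMes)(PCy3)(=CHPh) (3 mol %), CH2Cl2, 40 °C
Reagents that add atoms: none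
Why: Olefin cross-metathesis of a terminal alkene with acrylic acid is E-selective and favours the cross product because the acrylate partner homodimerises slowly.

Step 12
Reactants: 17 bis-silylated diol (C1 hydroxyl cis to methyl); 20 (2E)-5,5-diethoxypent-2-enoic acid
Product: 21 (1R,2R,3S,4R)-3-({[tert-butyl(dimethyl)silyl]oxy}methyl)-2-methyl-4-[(2R)-1-{[tert-butyl(dimethyl)silyl]oxy}-3-{[(2E)-5,5-diethoxypent-2-enoyl]oxy}propan-2-yl]cyclopentyl (2E)-5,5-diethoxypent-2-enoate
Conditions: 20 (3 equiv), PPh3, DIAD, PhMe, 0 °C → rt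
Reagents that add atoms: none
Why: Twofold Mitsunobu esterification: the primary hydroxyl is acylated and the C1 oxyphosphonium is displaced by the carboxylate in an SN2 step with inversion, anti to the adjacent methyl group, which turns the cis C1 alcohol into the required trans ester.

Step 13
Reactants: 22 (E)-crotonaldehyde
Product: 23 (2Z)-2-iodobut-2-enal
Conditions: I2, K2CO3, DMAP (20 mol %), THF/H2O (1:1), rt
Reagents that add atoms: iodine, II
Why: α-Iodination of an enal by conjugate addition of DMAP, iodination of the enolate and elimination (Baylis–Hillman-type pathway) returns the more stable geometry with methyl trans to CHO, that is cis to iodine.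

Step 14
Reactants: 23 (2Z)-2-iodobut-2-enal
Product: 24 (2Z)-2-iodobut-2-en-1-ol
Conditions: NaBH4, CeCl3·7H2O, MeOH, 0 °C
Reagents that add atoms: none
Why: Luche 1,2-reduction of the enal leaves the vinyl iodide and the alkene geometry untouched.

Step 15
Reactants: 24 (2Z)-2-iodobut-2-en-1-ol
Product: 25 tert-butyl{[(2Z)-2-iodobut-2-en-1-yl]oxy}dimethylsilane
Conditions: TBSCl, imidazole, CH2Cl2, rt
Reagents that add atoms: tert-butyldimethylsilyl chloride, CC(C)(C)[Si](C)(C)Cl
Why: Standard silylation of the allylic alcohol.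

Step 16
Reactants: 25 tert-butyl{[(2Z)-2-iodobut-2-en-1-yl]oxy}dimethylsilane
Product: 28 [(2E)-1-{[tert-butyl(dimethyl)silyl]oxy}but-2-en-2-yl]boronic acid (methyl cis to boron), via alkenyllithium 26 (not isolated), via lithium borate 27 (not isolated)
Conditions: t-BuLi (2.1 equiv), Et2O, −78 °C; B(Oi-Pr)3, −78 → 0 °C; 1 M HCl to pH 5
Reagents that add atoms: triisopropyl borate, CC(C)OB(OC(C)C)OC(C)C; water, O
Why: Iodine–lithium exchange with retention of alkene geometry, borylation of the alkenyllithium by the trialkyl borate and mild hydrolysis of the ate complex give the boronic acid.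

Step 17
Reactants: 21 core bis[(2E)-5,5-diethoxypent-2-enoate]; 28 [(2E)-1-{[tert-butyl(dimethyl)silyl]oxy}but-2-en-2-yl]boronic acid
Product: 29 fully protected bis-adduct, both enoates of 21 converted into (3S,4E)-4-({[tert-butyl(dimethyl)silyl]oxy}methyl)-3-(2,2-diethoxyethyl)hex-4-enoates
Conditions: 28 (6 equiv), [Rh(OH)((R)-binap)]2 (5 mol %), 1,4-dioxane/H2O (10:1), 50 °C
Reagents that add atoms: none
Why: Hayashi–Miyaura rhodium-catalysed asymmetric 1,4-addition, run twice in one flask: 28 transmetalates to the hydroxo complex of monovalent rhodium with retention of alkene geometry, the alkenylrhodium inserts the coordinated (E)-enoate to make the a3–a4 bond, and water protonates the oxa-π-allyl rhodium enolate and returns Rh–OH. The closest known reaction is the BINAP–rhodium addition of aryl- and alkenylboron reagents to β-alkyl acrylates; no ring is closed. Each a3 centre is set by the ligand alone: (R)-BINAP is expected to deliver the organic group to the Cα-re face of an (E)-enoate (mirror image of the known (S)-BINAP/Cα-si course), which is S here because alkenyl > CH2CO2R > CH2CH(OEt)2. Both enoates are unhindered and four or more bonds from the nearest core stereocentre, so catalyst control should be the same at each and should override the substrate. The step needs 1,4-insertion to be faster than protodeboronation and than β-silyloxy elimination from the α-branched alkenylrhodium; the excess of 28, the bulky, poorly coordinating OTBS group and the mild temperature serve this, and the absence of base protects the esters and acetals. The E-ethylidene geometry is carried over from 28 (methyl cis to boron).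

Step 18
Reactants: 29 fully protected bis-adduct
Product: 30 tetraol bis(diethyl acetal): core C3–CH2OH and C1′–CH2OH free, both acyl groups (3S,4E)-3-(2,2-diethoxyethyl)-4-(hydroxymethyl)hex-4-enoyl
Conditions: HF·pyridine, pyridine, THF, 0 °C → rt
Reagents that add atoms: none
Why: Fluoride cleavage of the four primary silyl ethers under acidic buffering should spare acetals and esters and avoid the base-induced 1,3-acyl shift between the two arms of C1′.

Step 19
Reactants: 30 tetraol bis(diethyl acetal)
Product: 31 bis-enal bis(diethyl acetal): both acyl groups (3S,4E)-3-(2,2-diethoxyethyl)-4-formylhex-4-enoyl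
Conditions: MnO2 (activated, excess), CH2Cl2, rt
Reagents that add atoms: none
Why: MnO2 oxidises only the two allylic alcohols to the (E)-enals, the saturated primary alcohols of the core being inert.

Step 20
Reactants: 31 bis-enal bis(diethyl acetal)
Product: 32 target, (1R,2R,3S,4R)-3-(hydroxymethyl)-2-methyl-4-[(2S)-1-hydroxy-3-{[(3S,4E)-4-formyl-3-(2-oxoethyl)hex-4-enoyl]oxy}propan-2-yl]cyclopentyl (3S,4E)-4-formyl-3-(2-oxoethyl)hex-4-enoate
Conditions: AcOH/THF/H2O (3:1:1), rt → 35 °C
Reagents that add atoms: water, O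
Why: Mild acid-catalysed acetal hydrolysis releases the two saturated aldehydes last, so that they never coexist with the allylic alcohols (which would form lactols), and avoids basic conditions that would move the acyl group on C1′.

**Compound list**

1 | (1S,4R)-cis-4-acetoxycyclopent-2-en-1-ol | CC(=O)O[C@@H]1C[C@H](O)C=C1 | starting material
2 | dimethyl malonate | COC(=O)CC(=O)OC | starting material
3 | dimethyl 2-[(1R,4S)-4-hydroxycyclopent-2-en-1-yl]propanedioate | COC(=O)C(C(=O)OC)[C@@H]1C[C@H](O)C=C1 | intermediate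
4 | methyl 2-[(1S,4S)-4-hydroxycyclopent-2-en-1-yl]acetate | COC(=O)C[C@@H]1C[C@H](O)C=C1 | intermediate
5 | methyl 2-[(1S)-4-oxocyclopent-2-en-1-yl]acetate | COC(=O)C[C@@H]1CC(=O)C=C1 | intermediate
6 | (chloromethyl)dimethyl(propan-2-yloxy)silane | CC(C)O[Si](C)(C)CCl | starting material
7 | {[dimethyl(propan-2-yloxy)silyl]methyl}magnesium chloride (not isolated) | CC(C)O[Si](C)(C)C[Mg]Cl | intermediate
8 | chloromagnesium enolate from 1,4-addition of 7 to 5, silylmethyl group trans to the acetate arm (not isolated) | COC(=O)C[C@@H]1CC(O[Mg]Cl)=C[C@H]1C[Si](C)(C)OC(C)C | intermediate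
9 | methyl 2-[(1S,2S,3R)-2-{[dimethyl(propan-2-yloxy)silyl]methyl}-3-methyl-4-oxocyclopentyl]acetate | COC(=O)C[C@@H]1CC(=O)[C@H](C)[C@H]1C[Si](C)(C)OC(C)C | intermediate
10 | methyl 2-[(1S,2S,3R)-2-(hydroxymethyl)-3-methyl-4-oxocyclopentyl]acetate | COC(=O)C[C@@H]1CC(=O)[C@H](C)[C@H]1CO | intermediate
11 | methyl 2-[(1S,2S,3R)-2-({[tert-butyl(dimethyl)silyl]oxy}methyl)-3-methyl-4-oxocyclopentyl]acetate | COC(=O)C[C@@H]1CC(=O)[C@H](C)[C@H]1CO[Si](C)(C)C(C)(C)C | intermediate
12 | methyl 2-[(1S,2S,3R,4S)-2-({[tert-butyl(dimethyl)silyl]oxy}methyl)-4-hydroxy-3-methylcyclopentyl]acetate (not isolated) | COC(=O)C[C@@H]1C[C@H](O)[C@H](C)[C@H]1CO[Si](C)(C)C(C)(C)C | intermediate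
13 | (1S,5S,6S,7R)-6-({[tert-butyl(dimethyl)silyl]oxy}methyl)-7-methyl-2-oxabicyclo[3.2.1]octan-3-one | O=C1C[C@@H]2C[C@H](O1)[C@H](C)[C@H]2CO[Si](C)(C)C(C)(C)C | intermediate
14 | lithium enolate of 13 (not isolated) | [Li]OC1=C[C@@H]2C[C@H](O1)[C@H](C)[C@H]2CO[Si](C)(C)C(C)(C)C | intermediate
15 | (1S,4S,5R,6S,7R)-6-({[tert-butyl(dimethyl)silyl]oxy}methyl)-4-(hydroxymethyl)-7-methyl-2-oxabicyclo[3.2.1]octan-3-one | O=C1[C@H](CO)[C@@H]2C[C@H](O1)[C@H](C)[C@H]2CO[Si](C)(C)C(C)(C)C | intermediate
16 | (1S,4S,5R,6S,7R)-4,6-bis({[tert-butyl(dimethyl)silyl]oxy}methyl)-7-methyl-2-oxabicyclo[3.2.1]octan-3-one | O=C1[C@H](CO[Si](C)(C)C(C)(C)C)[C@@H]2C[C@H](O1)[C@H](C)[C@H]2CO[Si](C)(C)C(C)(C)C | intermediate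
17 | (1S,2R,3S,4R)-4-[(2R)-1-{[tert-butyl(dimethyl)silyl]oxy}-3-hydroxypropan-2-yl]-3-({[tert-butyl(dimethyl)silyl]oxy}methyl)-2-methylcyclopentan-1-ol | OC[C@H](CO[Si](C)(C)C(C)(C)C)[C@@H]1C[C@H](O)[C@H](C)[C@H]1CO[Si](C)(C)C(C)(C)C | intermediate
18 | 4,4-diethoxybut-1-ene | C=CCC(OCC)OCC | starting material
19 | acrylic acid | C=CC(=O)O | starting material
20 | (2E)-5,5-diethoxypent-2-enoic acid | CCOC(OCC)C/C=C/C(=O)O | intermediate
21 | core bis[(2E)-5,5-diethoxypent-2-enoate] (esters on ring C1 and on one arm of C1′; TBS ethers on C3–CH2O and the other arm) | CCOC(OCC)C/C=C/C(=O)OC[C@H](CO[Si](C)(C)C(C)(C)C)[C@@H]1C[C@@H](OC(=O)/C=C/CC(OCC)OCC)[C@H](C)[C@H]1CO[Si](C)(C)C(C)(C)C | intermediate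
22 | (E)-crotonaldehyde | C/C=C/C=O | starting material
23 | (2Z)-2-iodobut-2-enal | C/C=C(/C=O)I | intermediate
24 | (2Z)-2-iodobut-2-en-1-ol | C/C=C(/CO)I | intermediate
25 | tert-butyl{[(2Z)-2-iodobut-2-en-1-yl]oxy}dimethylsilane | C/C=C(/CO[Si](C)(C)C(C)(C)C)I | intermediate
26 | alkenyllithium from 25, methyl cis to lithium (not isolated) | C/C=C(/CO[Si](C)(C)C(C)(C)C)[Li] | intermediate
27 | lithium alkenyl(triisopropoxy)borate from 26 (not isolated) | C/C=C(/CO[Si](C)(C)C(C)(C)C)[B-](OC(C)C)(OC(C)C)OC(C)C.[Li+] | intermediate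
28 | [(2E)-1-{[tert-butyl(dimethyl)silyl]oxy}but-2-en-2-yl]boronic acid | C/C=C(/CO[Si](C)(C)C(C)(C)C)B(O)O | intermediate
29 | fully protected bis-adduct (two (3S,4E)-4-(TBSOCH2)-3-(2,2-diethoxyethyl)hex-4-enoates on the bis-silylated core) | C/C=C(/CO[Si](C)(C)C(C)(C)C)[C@@H](CC(OCC)OCC)CC(=O)OC[C@H](CO[Si](C)(C)C(C)(C)C)[C@@H]1C[C@@H](OC(=O)C[C@H](CC(OCC)OCC)/C(CO[Si](C)(C)C(C)(C)C)=C\C)[C@H](C)[C@H]1CO[Si](C)(C)C(C)(C)C | intermediate
30 | tetraol bis(diethyl acetal) | C/C=C(/CO)[C@@H](CC(OCC)OCC)CC(=O)OC[C@H](CO)[C@@H]1C[C@@H](OC(=O)C[C@H](CC(OCC)OCC)/C(CO)=C\C)[C@H](C)[C@H]1CO | intermediate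
31 | bis-enal bis(diethyl acetal) | C/C=C(/C=O)[C@@H](CC(OCC)OCC)CC(=O)OC[C@H](CO)[C@@H]1C[C@@H](OC(=O)C[C@H](CC(OCC)OCC)/C(C=O)=C\C)[C@H](C)[C@H]1CO | intermediate
32 | CNP0192766.1 | C/C=C(/C=O)[C@@H](CC=O)CC(=O)OC[C@H](CO)[C@@H]1C[C@@H](OC(=O)C[C@H](CC=O)/C(C=O)=C\C)[C@H](C)[C@H]1CO | target

**Step count**

Total: 20 steps. Longest linear sequence: 15 steps (steps 1–10, 12, 17–20).

**Steps most likely to fail**

Step 17. Protodeboronation of 28 and β-silyloxy elimination from the α-branched alkenylrhodium may outrun insertion into the ester acceptor, so that the second addition stalls; the two enoates may also not be attacked with the same face selectivity. The fallback makes the a3–a4 bond at the fragment stage under auxiliary control and then esterifies. It sets out from acid 20 and iodide 25 and returns at 29. Acid 20 is activated with pivaloyl chloride/Et3N and coupled with lithiated (4R)-4-phenyl-1,3-oxazolidin-2-one to the N-enoyl imide (4R)-3-[(2E)-5,5-diethoxypent-2-enoyl]-4-phenyl-1,3-oxazolidin-2-one F1. Alkenyllithium 26 (from 25 as in step 16) is converted with MgBr2·OEt2 into the alkenylmagnesium bromide (methyl cis to magnesium) F2. With CuBr·SMe2 in THF at −78 °C, F2 should add to the magnesium-chelated s-cis imide on the face opposite the phenyl group and give the (3S)-adduct (4R)-3-[(3S,4E)-4-({[tert-butyl(dimethyl)silyl]oxy}methyl)-3-(2,2-diethoxyethyl)hex-4-enoyl]-4-phenyl-1,3-oxazolidin-2-one F3. LiOH/H2O2 in THF/H2O releases (3S,4E)-4-({[tert-butyl(dimethyl)silyl]oxy}methyl)-3-(2,2-diethoxyethyl)hex-4-enoic acid F4 and the auxiliary. Twofold Mitsunobu esterification of diol 17 with F4 under the conditions of step 12 gives 29.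

Step 12. Displacement at the hindered secondary oxyphosphonium may be slow, with elimination toward C2 competing, and the primary oxyphosphonium may be captured by the C1 hydroxyl (cyclodehydration). The fallback esterifies the two hydroxyls separately and inverts C1 by sulfonate displacement. It sets out from 17 and returns at 21. The primary hydroxyl is acylated selectively with 20 (EDC·HCl, DMAP cat., CH2Cl2, −10 °C) to the mono-enoate with the C1 hydroxyl free F5. MsCl/Et3N (CH2Cl2, 0 °C) gives the C1 methanesulfonate F6. The cesium salt of 20 (20, Cs2CO3, 18-crown-6, PhMe, 80 °C) displaces the mesylate with inversion to give 21.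

Step 4. Proton transfer between the magnesium enolate and the product ketone may scramble the enolate position and lead to methylation at C5, double methylation or incomplete methylation. The fallback installs the methyl group before the conjugate addition. It sets out from 5 and returns at 9. α-Iodination (I2, pyridine, CH2Cl2, rt) gives methyl 2-[(1S)-3-iodo-4-oxocyclopent-2-en-1-yl]acetate F7. Stille methylation (SnMe4, Pd2(dba)3, AsPh3, CuI, NMP, 60 °C) gives methyl 2-[(1S)-3-methyl-4-oxocyclopent-2-en-1-yl]acetate F8. Copper-catalysed addition of 7 (CuI, TMSCl, THF, −78 °C) anti to the C4 arm, followed by hydrolysis of the silyl enol ether with protonation and equilibration at C2 to the trans ketone, gives 9.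

Further compounds
F1 | step 17 | (4R)-3-[(2E)-5,5-diethoxypent-2-enoyl]-4-phenyl-1,3-oxazolidin-2-one | CCOC(OCC)C/C=C/C(=O)N1[C@H](c2ccccc2)COC1=O
F2 | step 17 | {1-{[tert-butyl(dimethyl)silyl]oxy}but-2-en-2-yl}magnesium bromide, methyl cis to magnesium | C/C=C(/CO[Si](C)(C)C(C)(C)C)[Mg]Br
F3 | step 17 | (4R)-3-[(3S,4E)-4-({[tert-butyl(dimethyl)silyl]oxy}methyl)-3-(2,2-diethoxyethyl)hex-4-enoyl]-4-phenyl-1,3-oxazolidin-2-one | C/C=C(/CO[Si](C)(C)C(C)(C)C)[C@@H](CC(OCC)OCC)CC(=O)N1[C@H](c2ccccc2)COC1=O
F4 | step 17 | (3S,4E)-4-({[tert-butyl(dimethyl)silyl]oxy}methyl)-3-(2,2-diethoxyethyl)hex-4-enoic acid | C/C=C(/CO[Si](C)(C)C(C)(C)C)[C@@H](CC(OCC)OCC)CC(=O)O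
F5 | step 12 | mono-enoate of 17 (primary hydroxyl acylated by 20, C1 hydroxyl free) | CCOC(OCC)C/C=C/C(=O)OC[C@H](CO[Si](C)(C)C(C)(C)C)[C@@H]1C[C@H](O)[C@H](C)[C@H]1CO[Si](C)(C)C(C)(C)C
F6 | step 12 | C1 methanesulfonate of F5 | CCOC(OCC)C/C=C/C(=O)OC[C@H](CO[Si](C)(C)C(C)(C)C)[C@@H]1C[C@H](OS(C)(=O)=O)[C@H](C)[C@H]1CO[Si](C)(C)C(C)(C)C
F7 | step 4 | methyl 2-[(1S)-3-iodo-4-oxocyclopent-2-en-1-yl]acetate | COC(=O)C[C@@H]1CC(=O)C(I)=C1
F8 | step 4 | methyl 2-[(1S)-3-methyl-4-oxocyclopent-2-en-1-yl]acetate | COC(=O)C[C@@H]1CC(=O)C(C)=C1
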